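## Retrosynthetic overview

1. The target is catechin-(4α→6)-catechin-(4α→6)-epicatechin. Rings are lettered A/B/C (top unit), D/E/F (middle unit) and G/H plus its own pyran ring (bottom unit). The last step is a global hydrogenolysis of twelve OBn groups and one C8–Br.
2. The key disconnection is the C4–C4a bond of both the top and the middle unit, not the interflavan bonds. Pyran rings C and F close together in a double dehydrative Friedel–Crafts cyclisation of an open-chain bis-carbinol, which also sets both C4 centres (3,4-trans).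
3. Regiocontrol is built in. In the open form, ring D is a symmetric aryl ether carrying the top chain para to its ether oxygen, so closure at either ortho carbon can only give the 4→6 link. The lower 4→6 link comes from a C6-iodo/C8-bromo epicatechin.
4. The bis-carbinol is assembled from one (2R,3S)-epoxy aldehyde used twice. Two aryl-metal 1,2-additions make the C4–aryl bonds, and two phenoxide SN2 epoxide openings with inversion make the O1–C2 bonds (2,3-trans).
5. Ring order: all aromatic rings and the bottom pyran ring are bought in, and rings C and F form simultaneously in the penultimate step.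

Assumption: in step 2 the sense of induction follows the usual face-shielding model for diarylprolinol silyl ethers, which assigns the (R)-catalyst to the (2R,3S)-epoxide; both catalyst antipodes are sold.

Assumption: the carbinol centres made in steps 6 and 7 are epimer mixtures carried on unseparated (left undefined in the SMILES), because ionisation in step 9 erases them.

## Route

Step 1
Reactants: 1 3,4-bis(benzyloxy)benzaldehyde
Product: 2 (E)-3-[3,4-bis(benzyloxy)phenyl]prop-2-enal
Conditions: Ph3P=CHCHO (1.1 equiv), toluene, 90 °C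
Reagents that add atoms: (triphenylphosphoranylidene)acetaldehyde, O=CC=P(c1ccccc1)(c1ccccc1)c1ccccc1
Why: Wittig olefination with the stabilised formyl ylide gives the E-enal, and this geometry later becomes the trans-epoxide.

Step 2
Reactants: 2 (E)-3-[3,4-bis(benzyloxy)phenyl]prop-2-enal
Product: 3 (2R,3S)-3-[3,4-bis(benzyloxy)phenyl]oxirane-2-carbaldehyde
Conditions: 35% aq. H2O2 (1.3 equiv), (R)-2-{bis[3,5-bis(trifluoromethyl)phenyl][(trimethylsilyl)oxy]methyl}pyrrolidine (10 mol %), CH2Cl2, rt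
Reagents that add atoms: hydrogen peroxide, OO
Why: In this iminium–enamine (Jørgensen-type) nucleophilic epoxidation the peroxide adds to the β-carbon on the face left open by the CAr2(OTMS) group and the enamine closes the ring, giving the trans-(2R,3S)-epoxide that fixes C3 (retained) and the pre-inversion configuration of C2 for both catechin units.

Step 3
Reactants: 4 (−)-epicatechin
Product: 5 5,7,3',4'-tetra-O-benzyl-(−)-epicatechin
Conditions: BnBr (4.4 equiv), K2CO3 (4.4 equiv), DMF, 0 °C → rt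
Reagents that add atoms: benzyl bromide, BrCc1ccccc1
Why: Williamson etherification with a carbonate base alkylates only the four phenols, leaves the 3-OH free and touches no stereocentre.

Step 4
Reactants: 5 5,7,3',4'-tetra-O-benzyl-(−)-epicatechin
Product: 7 8-bromo-6-iodo-5,7,3',4'-tetra-O-benzyl-(−)-epicatechin, via 8-bromide 6 (not isolated)
Conditions: NBS (1.0 equiv), CH2Cl2, −78 → 0 °C; then NIS (1.1 equiv), rt
Reagents that add atoms: N-bromosuccinimide, O=C1CCC(=O)N1Br; N-iodosuccinimide, O=C1CCC(=O)N1I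
Why: In this sequential electrophilic aromatic halogenation C8 is the most nucleophilic site of a 5,7-di-O-benzyl flavan and takes bromine first, so iodine can only enter the last free position of ring G, C6.

Step 5
Reactants: 8 3,5-bis(benzyloxy)phenol
Product: 9 [3,5-bis(benzyloxy)phenoxy]triisopropylsilane
Conditions: TIPSCl (1.1 equiv), imidazole (1.1 equiv), DMF, rt
Reagents that add atoms: chlorotriisopropylsilane, CC(C)[Si](Cl)(C(C)C)C(C)C
Why: O-silylation masks the phenol of future ring D with a bulky, non-directing group that shields both flanking ring positions in the next step.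

Step 6
Reactants: 9 [3,5-bis(benzyloxy)phenoxy]triisopropylsilane; 3 (2R,3S)-3-[3,4-bis(benzyloxy)phenyl]oxirane-2-carbaldehyde; 8 3,5-bis(benzyloxy)phenol
Product: 12 (1RS,2S,3R)-3-[3,5-bis(benzyloxy)phenoxy]-3-[3,4-bis(benzyloxy)phenyl]-1-[2,6-bis(benzyloxy)-4-(triisopropylsilyloxy)phenyl]propane-1,2-diol, via aryllithium 10 (not isolated), via epoxy carbinol 11 (not isolated)
Conditions: n-BuLi (1.0 equiv), THF, 0 °C, 1 h; 3, −78 °C; then 8 (2.5 equiv), DMF, 65 °C; H2O work-up
Reagents that add atoms: none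
Why: Directed ortho-metalation takes the only position flanked by two benzyloxy groups (para to OTIPS), the aryllithium adds 1,2 to the aldehyde, and the lithium phenoxide formed from 8 by proton transfer opens the epoxide by SN2 attack at the benzylic carbon with inversion, turning the trans-epoxide into the 2,3-trans (flavan 2R,3S) pattern while excess phenol buffers against Payne rearrangement.

Step 7
Reactants: 7 8-bromo-6-iodo-5,7,3',4'-tetra-O-benzyl-(−)-epicatechin; 3 (2R,3S)-3-[3,4-bis(benzyloxy)phenyl]oxirane-2-carbaldehyde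
Product: 14 (RS)-{(2S,3S)-3-[3,4-bis(benzyloxy)phenyl]oxiran-2-yl}[8-bromo-5,7,3',4'-tetra-O-benzyl-(−)-epicatechin-6-yl]methanol, via arylmagnesium alkoxide 13 (not isolated)
Conditions: i-PrMgCl·LiCl (2.1 equiv), THF, −20 °C; 3, −78 → −30 °C; H2O quench; Et3N-deactivated SiO2
Reagents that add atoms: none
Why: Halogen–magnesium exchange is far faster for iodide than for bromide on this electron-rich ring, so only C6 is metalated (the first equivalent deprotonates the 3-OH), and Grignard 1,2-addition to the aldehyde fixes the lower 4→6 bond with the epoxide intact.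

Step 8
Reactants: 12 the silyl ether diol from step 6; 14 the epoxy carbinol from step 7
Product: 16 6-[(1RS,2S,3R)-3-[3,4-bis(benzyloxy)phenyl]-3-{3,5-bis(benzyloxy)-4-[(1RS,2S,3R)-3-[3,5-bis(benzyloxy)phenoxy]-3-[3,4-bis(benzyloxy)phenyl]-1,2-dihydroxypropyl]phenoxy}-1,2-dihydroxypropyl]-8-bromo-5,7,3',4'-tetra-O-benzyl-(−)-epicatechin, via cesium phenoxide 15 (not isolated)
Conditions: CsF (1.2 equiv), BHT (1.0 equiv, hindered proton shuttle), DMF, 45 °C; H2O work-up
Reagents that add atoms: none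
Why: Fluoride cleaves the aryl silyl ether and the freed ring D phenoxide opens the epoxide of 14 at its benzylic carbon by SN2 with inversion (epoxide aryloxylation), giving the 2,3-trans (flavan 2R,3S) middle chain bound para to the top chain.

Step 9
Reactants: 16 the open-chain bis-carbinol from step 8
Product: 17 dodeca-O-benzyl catechin-(4α→6)-catechin-(4α→6)-(8-bromo)epicatechin
Conditions: Sc(OTf)3 (20 mol %), 4 Å MS, CH2Cl2 (1 mM), −40 → 0 °C
Reagents that add atoms: none
Why: Proposed new method: the Lewis acid ionises both 2,4,6-trioxygenated benzylic carbinols (much more labile than the C2–OAr ethers) to quinone-methide-type cations, and at high dilution each is captured by its tethered 3,5-dioxygenated aryl ether ring (ring A at C4, ring D at C4 of the middle unit) through a six-membered chair-like transition state with the C2 aryl, C3 hydroxyl and C4 aryl groups all equatorial and attack anti to the C3–O bond, so both new centres come out 3,4-trans (4α) whatever the carbinol configuration and the two equivalent ortho carbons of ring D both give the 4→6 isomer; the closest known reaction types are the intramolecular Friedel–Crafts cyclisations of benzylic alcohols and aryl glycidyl ethers to trans-4-arylchroman-3-ols and the 3,4-trans-selective arylation of 2,3-trans-flavan-4-yl cations.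

Step 10
Reactants: 17 the protected trimer from step 9
Product: 18 catechin-(4α→6)-catechin-(4α→6)-epicatechin (target)
Conditions: H2 (1 atm), Pd(OH)2/C, Et3N (1.1 equiv), THF–MeOH–H2O, rt
Reagents that add atoms: none
Why: Catalytic hydrogenolysis removes the twelve benzyl ethers and the aryl bromide in one operation, Et3N traps the HBr that would otherwise cleave the interflavan bonds, and no stereocentre is affected.

## Compound list

1 | 3,4-bis(benzyloxy)benzaldehyde | O=Cc1ccc(OCc9ccccc9)c(OCc9ccccc9)c1 | starting material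

2 | (E)-3-[3,4-bis(benzyloxy)phenyl]prop-2-enal | O=C/C=C/c1ccc(OCc9ccccc9)c(OCc9ccccc9)c1 | intermediate

3 | (2R,3S)-3-[3,4-bis(benzyloxy)phenyl]oxirane-2-carbaldehyde (trans) | O1[C@@H](c2ccc(OCc9ccccc9)c(OCc9ccccc9)c2)[C@@H]1C=O | intermediate

4 | (−)-epicatechin (2R,3R) | O[C@@H]1Cc2c(O)cc(O)cc2O[C@@H]1c1ccc(O)c(O)c1 | starting material

5 | 5,7,3',4'-tetra-O-benzyl-(−)-epicatechin | O[C@@H]1Cc2c(OCc9ccccc9)cc(OCc9ccccc9)cc2O[C@@H]1c1ccc(OCc9ccccc9)c(OCc9ccccc9)c1 | intermediate

6 | 8-bromo-5,7,3',4'-tetra-O-benzyl-(−)-epicatechin | O[C@@H]1Cc2c(OCc9ccccc9)cc(OCc9ccccc9)c(Br)c2O[C@@H]1c1ccc(OCc9ccccc9)c(OCc9ccccc9)c1 | intermediate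

7 | 8-bromo-6-iodo-5,7,3',4'-tetra-O-benzyl-(−)-epicatechin | O[C@@H]1Cc2c(OCc9ccccc9)c(I)c(OCc9ccccc9)c(Br)c2O[C@@H]1c1ccc(OCc9ccccc9)c(OCc9ccccc9)c1 | intermediate

8 | 3,5-bis(benzyloxy)phenol | Oc1cc(OCc9ccccc9)cc(OCc9ccccc9)c1 | starting material

9 | [3,5-bis(benzyloxy)phenoxy]triisopropylsilane | CC(C)[Si](C(C)C)(C(C)C)Oc1cc(OCc9ccccc9)cc(OCc9ccccc9)c1 | intermediate

10 | 2,6-bis(benzyloxy)-4-(triisopropylsilyloxy)phenyllithium | [Li]c1c(OCc9ccccc9)cc(O[Si](C(C)C)(C(C)C)C(C)C)cc1OCc9ccccc9 | intermediate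

11 | (RS)-[2,6-bis(benzyloxy)-4-(triisopropylsilyloxy)phenyl]{(2S,3S)-3-[3,4-bis(benzyloxy)phenyl]oxiran-2-yl}methanol | O1[C@@H](c2ccc(OCc9ccccc9)c(OCc9ccccc9)c2)[C@@H]1C(O)c1c(OCc9ccccc9)cc(O[Si](C(C)C)(C(C)C)C(C)C)cc1OCc9ccccc9 | intermediate

12 | (1RS,2S,3R)-3-[3,5-bis(benzyloxy)phenoxy]-3-[3,4-bis(benzyloxy)phenyl]-1-[2,6-bis(benzyloxy)-4-(triisopropylsilyloxy)phenyl]propane-1,2-diol (open top unit: rings A, B, D) | O(c1cc(OCc9ccccc9)cc(OCc9ccccc9)c1)[C@H](c1ccc(OCc9ccccc9)c(OCc9ccccc9)c1)[C@@H](O)C(O)c1c(OCc9ccccc9)cc(O[Si](C(C)C)(C(C)C)C(C)C)cc1OCc9ccccc9 | intermediate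

13 | 6-chloromagnesio-8-bromo-5,7,3',4'-tetra-O-benzyl-(−)-epicatechin 3-O-chloromagnesium alkoxide | Cl[Mg]O[C@@H]1Cc2c(OCc9ccccc9)c([Mg]Cl)c(OCc9ccccc9)c(Br)c2O[C@@H]1c1ccc(OCc9ccccc9)c(OCc9ccccc9)c1 | intermediate

14 | (RS)-{(2S,3S)-3-[3,4-bis(benzyloxy)phenyl]oxiran-2-yl}[8-bromo-5,7,3',4'-tetra-O-benzyl-(−)-epicatechin-6-yl]methanol | O1[C@@H](c2ccc(OCc9ccccc9)c(OCc9ccccc9)c2)[C@@H]1C(O)c1c(OCc9ccccc9)c(Br)c2c(c1OCc9ccccc9)C[C@@H](O)[C@@H](c1ccc(OCc9ccccc9)c(OCc9ccccc9)c1)O2 | intermediate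

15 | cesium phenoxide of desilylated 12 | O(c1cc(OCc9ccccc9)cc(OCc9ccccc9)c1)[C@H](c1ccc(OCc9ccccc9)c(OCc9ccccc9)c1)[C@@H](O)C(O)c1c(OCc9ccccc9)cc([O-])cc1OCc9ccccc9.[Cs+] | intermediate

16 | open-chain bis-carbinol (systematic name as in step 8; rings C and F still open) | O(c1cc(OCc9ccccc9)cc(OCc9ccccc9)c1)[C@H](c1ccc(OCc9ccccc9)c(OCc9ccccc9)c1)[C@@H](O)C(O)c1c(OCc9ccccc9)cc(O[C@H](c2ccc(OCc9ccccc9)c(OCc9ccccc9)c2)[C@@H](O)C(O)c2c(OCc9ccccc9)c(Br)c3c(c2OCc9ccccc9)C[C@@H](O)[C@@H](c2ccc(OCc9ccccc9)c(OCc9ccccc9)c2)O3)cc1OCc9ccccc9 | intermediate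

17 | dodeca-O-benzyl catechin-(4α→6)-catechin-(4α→6)-(8-bromo)epicatechin | O(Cc9ccccc9)c1cc(OCc9ccccc9)c2c(c1)O[C@H](c1ccc(OCc9ccccc9)c(OCc9ccccc9)c1)[C@@H](O)[C@@H]2c1c(OCc9ccccc9)cc2c(c1OCc9ccccc9)[C@@H](c1c(OCc9ccccc9)c(Br)c3c(c1OCc9ccccc9)C[C@@H](O)[C@@H](c1ccc(OCc9ccccc9)c(OCc9ccccc9)c1)O3)[C@H](O)[C@@H](c1ccc(OCc9ccccc9)c(OCc9ccccc9)c1)O2 | intermediate

18 | catechin-(4α→6)-catechin-(4α→6)-epicatechin | Oc1cc(O)c2c(c1)O[C@H](c1ccc(O)c(O)c1)[C@@H](O)[C@@H]2c1c(O)cc2c(c1O)[C@@H](c1c(O)cc3c(c1O)C[C@@H](O)[C@@H](c1ccc(O)c(O)c1)O3)[C@H](O)[C@@H](c1ccc(O)c(O)c1)O2 | target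

## Step count and risks

- **Total steps:** 10.
- **Longest linear sequence:** 6 steps, either 1, 2, 6, 8, 9, 10 or 3, 4, 7, 8, 9, 10.

**Step 9 (double cyclisation).** The risks are competing ionisation of the C2–OAr ethers, indane formation through ring B or ring E, incomplete 3,4-trans control, or closure of only one ring. The fallback closes the rings one at a time. It sets out from 12, where Sc(OTf)3 closes ring C alone and gives the ring-C-closed silyl ether F1. Its C4 configuration can be checked and purified at monomer size, and its phenoxide no longer carries a benzylic leaving group. CsF-triggered opening of epoxide 14 by this compound gives the half-open trimer F2. A second acid cyclisation then closes ring F and comes back to the route at 17.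

**Step 8 (fragment union).** Phenoxide 15 is a para-hydroxybenzylic alcohol anion that may expel hydroxide to a para-quinone methide, and both partners are large and labile. The fallback grows the chain linearly from the bottom with a small phenol that can be used in excess. It sets out from 14, which is opened with 8 (3 equiv, Cs2CO3 0.3 equiv, DMF) to give the bottom-half aryl ether F3. NIS then iodinates ring D para to its bulky ether oxygen and gives the para-iodide F4. Iodine–magnesium exchange (i-PrMgCl·LiCl, 4.1 equiv) and addition to 3 gives the ring D epoxy carbinol F5. Opening this epoxide with 8 comes back to the route at 16.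

**Step 6 (deprotonative lithiation).** Benzylic deprotonation of the OBn groups with Wittig rearrangement, or lithiation next to OTIPS, would erode yield and regiopurity. The fallback makes the carbanion by halogenation and exchange instead of deprotonation. It sets out from 9, where NBS (CH2Cl2, −78 °C) attacks the position remote from the TIPS group and gives the crystallisable para-bromide F6. Any ortho isomer is removed at this simple stage. Bromine–lithium exchange with n-BuLi at −78 °C then comes back to the route at 10.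

## Further compounds

F1 | step 9 | 4α-[2,6-bis(benzyloxy)-4-(triisopropylsilyloxy)phenyl]-5,7,3',4'-tetra-O-benzyl-(+)-catechin (ring-C-closed silyl ether) | O(Cc9ccccc9)c1cc(OCc9ccccc9)c2c(c1)O[C@H](c1ccc(OCc9ccccc9)c(OCc9ccccc9)c1)[C@@H](O)[C@@H]2c1c(OCc9ccccc9)cc(O[Si](C(C)C)(C(C)C)C(C)C)cc1OCc9ccccc9

F2 | step 9 | half-open trimer (ring C closed, ring F open, middle chain 1RS,2S,3R bound to C6 of 8-bromo-tetra-O-benzylepicatechin) | O(Cc9ccccc9)c1cc(OCc9ccccc9)c2c(c1)O[C@H](c1ccc(OCc9ccccc9)c(OCc9ccccc9)c1)[C@@H](O)[C@@H]2c1c(OCc9ccccc9)cc(O[C@H](c2ccc(OCc9ccccc9)c(OCc9ccccc9)c2)[C@@H](O)C(O)c2c(OCc9ccccc9)c(Br)c3c(c2OCc9ccccc9)C[C@@H](O)[C@@H](c2ccc(OCc9ccccc9)c(OCc9ccccc9)c2)O3)cc1OCc9ccccc9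

F3 | step 8 | bottom-half aryl ether: 6-{(1RS,2S,3R)-3-[3,5-bis(benzyloxy)phenoxy]-3-[3,4-bis(benzyloxy)phenyl]-1,2-dihydroxypropyl}-8-bromo-5,7,3',4'-tetra-O-benzyl-(−)-epicatechin | O(c1cc(OCc9ccccc9)cc(OCc9ccccc9)c1)[C@H](c1ccc(OCc9ccccc9)c(OCc9ccccc9)c1)[C@@H](O)C(O)c1c(OCc9ccccc9)c(Br)c2c(c1OCc9ccccc9)C[C@@H](O)[C@@H](c1ccc(OCc9ccccc9)c(OCc9ccccc9)c1)O2

F4 | step 8 | para-iodide of F3 (3,5-bis(benzyloxy)-4-iodophenoxy in ring D) | O(c1cc(OCc9ccccc9)c(I)c(OCc9ccccc9)c1)[C@H](c1ccc(OCc9ccccc9)c(OCc9ccccc9)c1)[C@@H](O)C(O)c1c(OCc9ccccc9)c(Br)c2c(c1OCc9ccccc9)C[C@@H](O)[C@@H](c1ccc(OCc9ccccc9)c(OCc9ccccc9)c1)O2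

F5 | step 8 | ring D epoxy carbinol (F3 carrying (RS)-hydroxy{(2S,3S)-3-[3,4-bis(benzyloxy)phenyl]oxiran-2-yl}methyl para to the ring D ether oxygen) | O1[C@@H](c2ccc(OCc9ccccc9)c(OCc9ccccc9)c2)[C@@H]1C(O)c1c(OCc9ccccc9)cc(O[C@H](c2ccc(OCc9ccccc9)c(OCc9ccccc9)c2)[C@@H](O)C(O)c2c(OCc9ccccc9)c(Br)c3c(c2OCc9ccccc9)C[C@@H](O)[C@@H](c2ccc(OCc9ccccc9)c(OCc9ccccc9)c2)O3)cc1OCc9ccccc9

F6 | step 6 | [3,5-bis(benzyloxy)-4-bromophenoxy]triisopropylsilane (para-bromide) | CC(C)[Si](C(C)C)(C(C)C)Oc1cc(OCc9ccccc9)c(Br)c(OCc9ccccc9)c1
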